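In germacrane numbering the target is a 2,3-epoxy alcohol. The C9 carbinol of the ten-membered ring adjoins the C1–C10 epoxide, so the ring is opened at C9–C10 into an (E)-alkenyl iodide and an α-acyloxy aldehyde. One Nozaki–Hiyama–Kishi cyclisation closes the carbocycle, carries over the E geometry of C1=C10 and creates C9 while the finished α-methylene lactone and the isobutyrate look on. The cis-fused lactone (C6–C7) and the Z C4=C5 bond act as the turn. The precursor is an open-chain lactone, made in one zinc Barbier step from a prenol-derived Z-enal and an allylic bromide from (S)-glyceraldehyde acetonide (C7–C9). A hydroxyl-guided epoxidation ends the route.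

Key step: step 11

Atom labels (germacrane numbering): C1–C10 are the ring carbons. C11, C12 and C13 are the lactone α-carbon, carbonyl and exocyclic methylene. C14 is the methyl on C10 and C15 the methyl on C4. O6, O8 and O9 are the oxygens on C6, C8 and C9.
Assumption: the carbinol centre of 11 and the orthoester carbon of 17 form as mixtures and are left undefined, because both are lost again (steps 6 and 9).

Step 1
Reactants: 1 prenol (3-methylbut-2-en-1-ol); 2 1-bromobut-2-yne
Product: 4 (Z)-3-methyloct-2-en-6-yn-1-ol, via dilithiated prenol 3 (not isolated)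
Conditions: n-BuLi (2.2 equiv), TMEDA (2.2 equiv), Et2O, 0 °C to rt; then 2, −78 °C to rt
Reagents that add atoms: none
Why: Alkoxide-directed allylic dilithiation removes a proton from the methyl group cis to CH2OLi, and SN2 alkylation of the chelated allyllithium 3 at its primary terminus by the propargylic bromide fixes the Z C4=C5 bond (known dianion alkylation of allylic alcohols).

Step 2
Reactants: 4 (Z)-3-methyloct-2-en-6-yn-1-ol
Product: 6 (2Z,6E)-7-iodo-3-methylocta-2,6-dien-1-ol, via alkenylzirconocene 5 (not isolated)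
Conditions: Cp2Zr(H)Cl (3 equiv), THF, rt to 40 °C, dark; then I2, 0 °C
Reagents that add atoms: iodine, II
Why: Hydrozirconation–iodination: once the hydroxyl is bound as zirconium alkoxide, syn addition of Zr–H and equilibration by excess reagent place zirconium on the methyl-bearing carbon C10, and iodinolysis with retention should give the E-iodide, the trisubstituted alkene being inert.

Step 3
Reactants: 6 (2Z,6E)-7-iodo-3-methylocta-2,6-dien-1-ol
Product: 7 (2Z,6E)-7-iodo-3-methylocta-2,6-dienal
Conditions: TEMPO (10 mol %), PhI(OAc)2 (1.1 equiv), CH2Cl2, 0 °C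
Reagents that add atoms: none
Why: Oxoammonium-mediated (TEMPO) oxidation of the allylic alcohol is mild enough to deliver the Z-enal without Z to E isomerisation and leaves the alkenyl iodide alone.

Step 4
Reactants: 8 (R)-solketal, [(4R)-2,2-dimethyl-1,3-dioxolan-4-yl]methanol
Product: 9 (S)-glyceraldehyde acetonide, (4S)-2,2-dimethyl-1,3-dioxolane-4-carbaldehyde
Conditions: TEMPO (5 mol %), PhI(OAc)2 (1.1 equiv), CH2Cl2, rt; distilled and used at once
Reagents that add atoms: none
Why: The same oxoammonium oxidation converts the primary alcohol into the aldehyde without touching the acetal or the chiral-pool stereocentre, which becomes C8.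

Step 5
Reactants: 9 (S)-glyceraldehyde acetonide; 10 methyl acrylate
Product: 11 methyl 2-{[(4S)-2,2-dimethyl-1,3-dioxolan-4-yl](hydroxy)methyl}prop-2-enoate (carbinol epimers)
Conditions: DABCO (1 equiv), 10 (3 equiv), 1,4-dioxane/H2O 1:1, rt
Reagents that add atoms: none
Why: Morita–Baylis–Hillman reaction: the DABCO–acrylate zwitterion attacks the aldehyde and forms C7–C11, the new carbinol centre is irrelevant and C8 is untouched.

Step 6
Reactants: 11 Morita–Baylis–Hillman adduct
Product: 12 methyl (Z)-2-(bromomethyl)-3-[(4R)-2,2-dimethyl-1,3-dioxolan-4-yl]prop-2-enoate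
Conditions: NBS (1.3 equiv), Me2S (1.4 equiv), CH2Cl2, 0 °C to rt
Reagents that add atoms: N-bromosuccinimide, O=C1CCC(=O)N1Br
Why: Bromination with allylic transposition (SN2' attack of bromide on the alkoxysulfonium salt) is the standard conversion of such adducts into the preferred (Z)-2-(bromomethyl)enoate, in which C8 is cis to CH2Br, under conditions that spare the acetonide.

Step 7
Reactants: 7 (2Z,6E)-7-iodo-3-methylocta-2,6-dienal; 12 allylic bromide
Product: 15 (4S,5S)-4-[(4R)-2,2-dimethyl-1,3-dioxolan-4-yl]-5-[(1Z,5E)-6-iodo-2-methylhepta-1,5-dien-1-yl]-3-methylideneoxolan-2-one, via allylzinc bromide 13 (not isolated), via hydroxy ester 14 (not isolated)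
Conditions: activated Zn dust (2 equiv), THF, 0 °C to rt; aq. NH4Cl work-up; then PPTS (10 mol %), toluene, 45 °C
Reagents that add atoms: none
Why: Barbier-type 2-(methoxycarbonyl)allylation followed by lactonisation: allylzinc 13, in which C8 stays cis to CH2Zn, bonds through its γ-carbon C7 to the Re face of the enal in a closed chair transition state with the alkenyl residue equatorial (syn adduct 14, hence the cis C6/C7 lactone), and the C7 face is chosen by the dioxolane, whose O8 sits inside and coordinated to zinc so that C6 arrives anti to C9, giving 6S,7S next to 8R, while alkenyl iodide and acetonide are inert to zinc and PPTS.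

Step 8
Reactants: 15 lactone acetonide
Product: 16 (4R,5S)-4-[(1R)-1,2-dihydroxyethyl]-5-[(1Z,5E)-6-iodo-2-methylhepta-1,5-dien-1-yl]-3-methylideneoxolan-2-one
Conditions: AcOH/H2O/THF 3:1:1, 40 °C
Reagents that add atoms: none
Why: Mild acid-catalysed acetal hydrolysis frees the C8,C9-diol while the lactone, the alkenyl iodide and the alkenes are stable (the descriptor at C7 changes only through CIP priorities).

Step 9
Reactants: 16 diol
Product: 18 (1R)-2-hydroxy-1-{(2S,3S)-2-[(1Z,5E)-6-iodo-2-methylhepta-1,5-dien-1-yl]-4-methylidene-5-oxooxolan-3-yl}ethyl 2-methylpropanoate, via cyclic orthoester 17 (not isolated)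
Conditions: (MeO)3CCH(CH3)2 (1.5 equiv), PPTS (5 mol %), CH2Cl2, rt; then AcOH/H2O 4:1, 0 °C
Reagents that add atoms: trimethyl orthoisobutyrate, COC(OC)(OC)C(C)C; water, O
Why: Regioselective monoacylation through a cyclic orthoester: acid-catalysed exchange gives 17, and its kinetic hydrolysis expels the primary C9 hydroxyl from the hemi-orthoester, which leaves the isobutyrate on the secondary O8 with C8 untouched.

Step 10
Reactants: 18 hydroxy isobutyrate
Product: 19 (1R)-1-{(2S,3S)-2-[(1Z,5E)-6-iodo-2-methylhepta-1,5-dien-1-yl]-4-methylidene-5-oxooxolan-3-yl}-2-oxoethyl 2-methylpropanoate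
Conditions: Dess–Martin periodinane (1.3 equiv), CH2Cl2, 0 °C to rt; used at once
Reagents that add atoms: none
Why: Dess–Martin oxidation of the primary alcohol is fast and non-basic, so neither acyl migration from O8 to O9 nor epimerisation of the α-acyloxy aldehyde at C8 should intervene.

Step 11
Reactants: 19 iodoalkenyl aldehyde
Product: 21 (1(10)E,4Z,6S,7S,8R,9R)-9-hydroxy-8-(isobutyryloxy)germacra-1(10),4,11(13)-trien-12,6-olide, via alkenylchromium dichloride 20 (not isolated)
Conditions: CrCl2 (10 equiv), NiCl2 (0.1 equiv), DMSO/THF, 19 added by syringe pump to 1 mM, rt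
Reagents that add atoms: none
Why: Zerovalent nickel (from NiCl2 and CrCl2) inserts into the C10–I bond with retention, transmetallation gives alkenylchromium 20 (trivalent chromium), and this adds to the C9 aldehyde; the closest known reaction type is the Nozaki–Hiyama–Kishi macrocyclisation of iodoalkenyl aldehydes to medium and large carbocycles. The ten-membered ring closes in a 10-exo-trig mode, helped by high dilution and by the cis-fused lactone and the Z C4=C5 bond, which hold both arms on one face. The E geometry of C1=C10 is carried over from 19. C9 is set by macrocyclic control: only hydrogen fits inside the ring at C8 and C9, and with C7–C8–C9–C10 extended the O8 ester and the bulky O9–chromium group both point outward only if C10 attacks the Re face (8,9-syn, 9R in 21), whereas the open-chain Felkin–Anh preference of alkenylchromium reagents for the anti isomer is weak. The step needs chemoselectivity for the aldehyde over lactone, isobutyrate and acrylate, which the low basicity and the aldehyde selectivity of organochromium reagents secure.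

Step 12
Reactants: 21 macrocyclic allylic alcohol
Product: 22 target, (1R,4Z,6S,7S,8R,9S,10R)-1,10-epoxy-9-hydroxy-8-(isobutyryloxy)germacra-4,11(13)-dien-12,6-olide
Conditions: mCPBA (1.05 equiv), CH2Cl2/aq. pH 8 phosphate buffer, 0 °C
Reagents that add atoms: mCPBA, O=C(OO)c1cccc(Cl)c1
Why: Hydroxyl-directed Prilezhaev epoxidation: the E C1=C10 bond stands perpendicular to the ring so only its outer face is open, the outward C9–OH (O9–C9–C10=C1 near 130°) hydrogen-bonds the peracid on that face and should give the (1R,10R) threo epoxy alcohol, while C4=C5 (deactivated by allylic O6) and the electron-poor C11=C13 stay untouched.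

Compound list
1 | prenol (3-methylbut-2-en-1-ol) | CC(C)=CCO | starting material
2 | 1-bromobut-2-yne | CC#CCBr | starting material
3 | dilithiated prenol (Z-allyllithium alkoxide) | [Li]OC/C=C(/C)C[Li] | intermediate
4 | (Z)-3-methyloct-2-en-6-yn-1-ol | OC/C=C(/C)CCC#CC | intermediate
5 | (E)-alkenylzirconocene chloride of 4, O-zirconated | Cl[Zr](C1C=CC=C1)(C1C=CC=C1)OC/C=C(/C)CC/C=C(\C)[Zr](Cl)(C1C=CC=C1)C1C=CC=C1 | intermediate
6 | (2Z,6E)-7-iodo-3-methylocta-2,6-dien-1-ol | OC/C=C(/C)CC/C=C(\C)I | intermediate
7 | (2Z,6E)-7-iodo-3-methylocta-2,6-dienal | O=C/C=C(/C)CC/C=C(\C)I | intermediate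
8 | (R)-solketal | OC[C@@H]1COC(C)(C)O1 | starting material
9 | (S)-glyceraldehyde acetonide | O=C[C@@H]1COC(C)(C)O1 | intermediate
10 | methyl acrylate | C=CC(=O)OC | starting material
11 | methyl 2-{[(4S)-2,2-dimethyl-1,3-dioxolan-4-yl](hydroxy)methyl}prop-2-enoate (carbinol epimers) | C=C(C(=O)OC)C(O)[C@@H]1COC(C)(C)O1 | intermediate
12 | methyl (Z)-2-(bromomethyl)-3-[(4R)-2,2-dimethyl-1,3-dioxolan-4-yl]prop-2-enoate | COC(=O)/C(CBr)=C/[C@@H]1COC(C)(C)O1 | intermediate
13 | allylzinc bromide from 12 | COC(=O)/C(C[Zn]Br)=C/[C@@H]1COC(C)(C)O1 | intermediate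
14 | methyl (3S,4S,5Z,9E)-3-[(4R)-2,2-dimethyl-1,3-dioxolan-4-yl]-4-hydroxy-10-iodo-6-methyl-2-methylideneundeca-5,9-dienoate | C=C(C(=O)OC)[C@@H]([C@@H](O)/C=C(/C)CC/C=C(\C)I)[C@@H]1COC(C)(C)O1 | intermediate
15 | (4S,5S)-4-[(4R)-2,2-dimethyl-1,3-dioxolan-4-yl]-5-[(1Z,5E)-6-iodo-2-methylhepta-1,5-dien-1-yl]-3-methylideneoxolan-2-one | C=C1C(=O)O[C@@H](/C=C(/C)CC/C=C(\C)I)[C@H]1[C@@H]2COC(C)(C)O2 | intermediate
16 | (4R,5S)-4-[(1R)-1,2-dihydroxyethyl]-5-[(1Z,5E)-6-iodo-2-methylhepta-1,5-dien-1-yl]-3-methylideneoxolan-2-one | C=C1C(=O)O[C@@H](/C=C(/C)CC/C=C(\C)I)[C@H]1[C@H](CO)O | intermediate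
17 | cyclic orthoester of 16 (2-isopropyl-2-methoxy-1,3-dioxolane on O8/O9) | C=C1C(=O)O[C@@H](/C=C(/C)CC/C=C(\C)I)[C@H]1[C@@H]2COC(OC)(C(C)C)O2 | intermediate
18 | (1R)-2-hydroxy-1-{(2S,3S)-2-[(1Z,5E)-6-iodo-2-methylhepta-1,5-dien-1-yl]-4-methylidene-5-oxooxolan-3-yl}ethyl 2-methylpropanoate | C=C1C(=O)O[C@@H](/C=C(/C)CC/C=C(\C)I)[C@H]1[C@H](CO)OC(=O)C(C)C | intermediate
19 | (1R)-1-{(2S,3S)-2-[(1Z,5E)-6-iodo-2-methylhepta-1,5-dien-1-yl]-4-methylidene-5-oxooxolan-3-yl}-2-oxoethyl 2-methylpropanoate | C=C1C(=O)O[C@@H](/C=C(/C)CC/C=C(\C)I)[C@H]1[C@H](C=O)OC(=O)C(C)C | intermediate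
20 | alkenylchromium dichloride from 19 | C=C1C(=O)O[C@@H](/C=C(/C)CC/C=C(\C)[Cr](Cl)Cl)[C@H]1[C@H](C=O)OC(=O)C(C)C | intermediate
21 | (1(10)E,4Z,6S,7S,8R,9R)-9-hydroxy-8-(isobutyryloxy)germacra-1(10),4,11(13)-trien-12,6-olide | C=C1C(=O)O[C@H]2/C=C(/C)CC/C=C(\C)[C@@H](O)[C@H](OC(=O)C(C)C)[C@@H]12 | intermediate
22 | (1R,4Z,6S,7S,8R,9S,10R)-1,10-epoxy-9-hydroxy-8-(isobutyryloxy)germacra-4,11(13)-dien-12,6-olide | C=C1C(=O)O[C@H]2/C=C(/C)CC[C@H]3O[C@]3(C)[C@@H](O)[C@H](OC(=O)C(C)C)[C@@H]12 | target

Total step count: 12. Longest linear sequence: 9 steps (steps 1–3 then 7–12, or steps 4–6 then 7–12).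

Steps most likely to fail

Step 11. C10 may add to the Si face of the aldehyde, following the open-chain Felkin–Anh sense. Oligomerisation may compete with ring closure, and divalent chromium may reductively remove the α-acyloxy group.

Step 7. Facial selectivity at C7 relative to the dioxolane may be poor if zinc coordination by O8 is lost. The syn selectivity may also erode through geometric equilibration of the allylzinc. Fallback, from 11 back to 15:
- Acetylation (Ac2O, DMAP, pyridine) gives the acetate F1.
- Copper-catalysed SN2' borylation (B2pin2, CuCl, LiCl, KOAc, DMF) gives the configurationally stable (E)-allylboronate F2, with C8 cis to CH2B.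
- Allylboration of 7 is catalysed by a BINOL-derived chiral phosphoric acid of the antipode that favours the Re face of the enal. It passes through a rigid closed chair state in which reagent control supports or overrides the dioxolane.
- Work-up gives 14, which lactonises with PPTS to 15.

Step 12. Facial selectivity may be poor if the ring populates the conformer with the C9–OH folded over the alkene. Epoxidation may compete at C4=C5, and acid may trigger transannular opening of the new epoxide. Fallback, from 21 back to 22: hydrogen-bond delivery is replaced by conformational locking.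
- Silylation (TESOTf, 2,6-lutidine, CH2Cl2, −78 °C) gives the triethylsilyl ether F3. Its bulky OSiEt3 group can only occupy the outward position at C9, which fixes which face of C1=C10 is exposed.
- Acid-free epoxidation with dimethyldioxirane (acetone/CH2Cl2, −20 °C) gives the epoxy silyl ether F4.
- HF·pyridine buffered with pyridine (THF, 0 °C) releases 22.

Further compounds
F1 | step 7 | methyl 2-{acetoxy[(4S)-2,2-dimethyl-1,3-dioxolan-4-yl]methyl}prop-2-enoate (epimers at the acetoxy carbon) | C=C(C(=O)OC)C(OC(C)=O)[C@@H]1COC(C)(C)O1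
F2 | step 7 | methyl (E)-3-[(4R)-2,2-dimethyl-1,3-dioxolan-4-yl]-2-[(4,4,5,5-tetramethyl-1,3,2-dioxaborolan-2-yl)methyl]prop-2-enoate | COC(=O)/C(CB1OC(C)(C)C(C)(C)O1)=C/[C@@H]2COC(C)(C)O2
F3 | step 12 | 9-O-triethylsilyl ether of 21 | C=C1C(=O)O[C@H]2/C=C(/C)CC/C=C(\C)[C@@H](O[Si](CC)(CC)CC)[C@H](OC(=O)C(C)C)[C@@H]12
F4 | step 12 | 9-O-triethylsilyl ether of 22 | C=C1C(=O)O[C@H]2/C=C(/C)CC[C@H]3O[C@]3(C)[C@@H](O[Si](CC)(CC)CC)[C@H](OC(=O)C(C)C)[C@@H]12
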